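**Strategy.** Number the quinone ring C1 (C=O), C2 (OMe), C3 (indol-3-yl), C4 (C=O), C5 (OMe), C6 (7-prenylindol-3-yl). The ring is cut at C3–C4 and C5–C6. This exposes a hidden pattern: C4–C5 is an oxalyl unit, and C6–C1–C2–C3 is an open-chain 1,4-bis(indol-3-yl)butane-2,3-dione whose acidic α-methylenes become C3 and C6. In one operation a double Claisen condensation of this diketone with dimethyl oxalate forges both bonds, closes the six-membered ring and delivers the 2,5-dihydroxy-1,4-benzoquinone at the correct oxidation level, without protecting groups. O-Methylation finishes the synthesis. The unsymmetrical diketone comes from two indole-3-acetic acids and an oxamide linchpin.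

Key step: step 4

Remark: the target has no stereocentre. Enolisable dicarbonyl intermediates are drawn as keto forms although they will exist largely as enols, and the adducts 10 and 11 exist in the flask as lithium salts (drawn neutral).

**Step 1**
Reactants: 1 (2-bromophenyl)hydrazine hydrochloride; 2 methyl 4,4-dimethoxybutanoate
Product: 4 methyl 2-(7-bromo-1H-indol-3-yl)acetate, via arylhydrazone 3 (not isolated)
Conditions: H2SO4 (10 % v/v), MeOH, 65 °C
Reagents that add atoms: none
Why: Fischer indole synthesis; the acetal gives the arylhydrazone of methyl 4-oxobutanoate, whose [3,3]-sigmatropic shift can only use the one free ortho carbon, so bromine must end at C7 and the CH2CO2Me arm at C3.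

**Step 2**
Reactants: 4 methyl 2-(7-bromo-1H-indol-3-yl)acetate; 5 tributyl(3-methylbut-2-en-1-yl)stannane
Product: 7 2-[7-(3-methylbut-2-en-1-yl)-1H-indol-3-yl]acetic acid, via methyl ester 6 (not isolated)
Conditions: Pd(PPh3)4 (5 mol %), 1,4-dioxane, 100 °C; then LiOH, H2O, 40 °C; HCl work-up
Reagents that add atoms: lithium hydroxide, [Li+].[OH-]
Why: Stille coupling (oxidative addition of zerovalent palladium into C7–Br, prenyl transfer at the unsubstituted CH2 terminus, reductive elimination) should give the linear 7-prenyl arene, and saponification in the same pot lets the acid be separated from tin residues by base extraction.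

**Step 3**
Reactants: 7 2-[7-(3-methylbut-2-en-1-yl)-1H-indol-3-yl]acetic acid; 8 1,4-dimethylpiperazine-2,3-dione; 9 2-(1H-indol-3-yl)acetic acid
Product: 13 1-(1H-indol-3-yl)-4-[7-(3-methylbut-2-en-1-yl)-1H-indol-3-yl]butane-2,3-dione, via mono-adduct hemiaminal 10 (not isolated), via bis-hemiaminal 11 (not isolated), via diketo diacid 12 (not isolated)
Conditions: 7, LiN(iPr)2 (3.1 equiv), THF, −78 to 0 °C; add to 8, −78 °C; then 9 pre-treated with LiN(iPr)2 (3.1 equiv; 1.5 equiv of 9), −78 °C to rt; 1 M HCl, 0 °C to rt
Reagents that add atoms: none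
Why: Ivanov-type C-acylation; each trilithiated indole-3-acetic acid should add once to one amide carbonyl of the piperazinedione, the ring-bound tetrahedral alkoxides block over-addition and allow two different nucleophiles in sequence (the established unsymmetrical α-dione synthesis from this reagent), and acid hydrolysis releases the bis-β-keto acid, which loses two CO2 at room temperature.

**Step 4**
Reactants: 13 1-(1H-indol-3-yl)-4-[7-(3-methylbut-2-en-1-yl)-1H-indol-3-yl]butane-2,3-dione; 14 dimethyl oxalate
Product: 16 2,5-dihydroxy-3-(1H-indol-3-yl)-6-[7-(3-methylbut-2-en-1-yl)-1H-indol-3-yl]cyclohexa-2,5-diene-1,4-dione, via triketo ester 15 (not isolated)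
Conditions: NaOMe (5 equiv), 14 (1.5 equiv), MeOH–THF, 0 to 60 °C, argon, 13 added slowly; then 1 M HCl
Reagents that add atoms: none
Why: Double Claisen condensation: methoxide forms the enolate at the indol-3-ylmethylene carbon (future C3), which C-acylates one ester carbonyl of dimethyl oxalate (future C4) to give 15, and the second enolate at the 7-prenylindol-3-ylmethylene carbon (future C6) then attacks the remaining methyl ester (future C5) with loss of methoxide. The resulting cyclohexane-1,2,4,5-tetraone tautomerises to the 2,5-dihydroxy-1,4-benzoquinone, whose delocalised dianion is the thermodynamic sink that pulls both reversible acylations forward. The closest known reactions are the double Claisen condensations of 1,3-diarylacetones with dialkyl oxalates to cyclopentanetriones and Dieckmann-type closures to 3,6-disubstituted 2,5-dihydroxybenzoquinones. The ring closes by a 6-(enolendo)-exo-trig acyl substitution, and no stereocentre is formed. The step needs cross- over self-condensation and C- over O-acylation: excess non-enolisable oxalate with slow addition of 13 should suppress diketone self-aldol, O-acylation and the competing five-ring aldol are reversible under methoxide, and either methylene may react first because both orders converge on 16. The indole N–H groups need no protection because any N-oxalyl amide would be cleaved again by methoxide.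

**Step 5**
Reactants: 16 2,5-dihydroxy-3-(1H-indol-3-yl)-6-[7-(3-methylbut-2-en-1-yl)-1H-indol-3-yl]cyclohexa-2,5-diene-1,4-dione
Product: 17 3-(1H-indol-3-yl)-2,5-dimethoxy-6-[7-(3-methylbut-2-en-1-yl)-1H-indol-3-yl]cyclohexa-2,5-diene-1,4-dione
Conditions: TMSCHN2 (2.5 equiv), MeOH–toluene, 0 °C to rt
Reagents that add atoms: (trimethylsilyl)diazomethane, C[Si](C)(C)C=[N+]=[N-]
Why: O-Methylation of the two vinylogous carboxylic acid hydroxyls by the diazomethane equivalent should leave the much less acidic indole N–H groups and the prenyl alkene untouched, and the para-quinoid 2,5-dimethoxy form is the usual product for 3,6-disubstituted 2,5-dihydroxybenzoquinones.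

**Compound list**
1 | (2-bromophenyl)hydrazine hydrochloride | NNc1ccccc1Br.Cl | starting material
2 | methyl 4,4-dimethoxybutanoate | COC(OC)CCC(=O)OC | starting material
3 | methyl 4-[2-(2-bromophenyl)hydrazinylidene]butanoate (E/Z mixture) | COC(=O)CCC=NNc1ccccc1Br | intermediate
4 | methyl 2-(7-bromo-1H-indol-3-yl)acetate | COC(=O)Cc1c[nH]c2c(Br)cccc12 | intermediate
5 | tributyl(3-methylbut-2-en-1-yl)stannane | CCCC[Sn](CCCC)(CCCC)CC=C(C)C | starting material
6 | methyl 2-[7-(3-methylbut-2-en-1-yl)-1H-indol-3-yl]acetate | COC(=O)Cc1c[nH]c2c(CC=C(C)C)cccc12 | intermediate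
7 | 2-[7-(3-methylbut-2-en-1-yl)-1H-indol-3-yl]acetic acid | OC(=O)Cc1c[nH]c2c(CC=C(C)C)cccc12 | intermediate
8 | 1,4-dimethylpiperazine-2,3-dione | CN1CCN(C)C(=O)C1=O | starting material
9 | 2-(1H-indol-3-yl)acetic acid | OC(=O)Cc1c[nH]c2ccccc12 | starting material
10 | 2-(2-hydroxy-1,4-dimethyl-3-oxopiperazin-2-yl)-2-[7-(3-methylbut-2-en-1-yl)-1H-indol-3-yl]acetic acid (diastereomer mixture) | CN1CCN(C)C(O)(C(C(=O)O)c2c[nH]c3c(CC=C(C)C)cccc23)C1=O | intermediate
11 | 2-{3-[carboxy(1H-indol-3-yl)methyl]-2,3-dihydroxy-1,4-dimethylpiperazin-2-yl}-2-[7-(3-methylbut-2-en-1-yl)-1H-indol-3-yl]acetic acid (diastereomer mixture) | CN1CCN(C)C(O)(C(C(=O)O)c2c[nH]c3ccccc23)C1(O)C(C(=O)O)c1c[nH]c2c(CC=C(C)C)cccc12 | intermediate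
12 | 2-(1H-indol-3-yl)-5-[7-(3-methylbut-2-en-1-yl)-1H-indol-3-yl]-3,4-dioxohexanedioic acid (diastereomer mixture) | OC(=O)C(c1c[nH]c2ccccc12)C(=O)C(=O)C(C(=O)O)c1c[nH]c2c(CC=C(C)C)cccc12 | intermediate
13 | 1-(1H-indol-3-yl)-4-[7-(3-methylbut-2-en-1-yl)-1H-indol-3-yl]butane-2,3-dione | O=C(Cc1c[nH]c2ccccc12)C(=O)Cc1c[nH]c2c(CC=C(C)C)cccc12 | intermediate
14 | dimethyl oxalate | COC(=O)C(=O)OC | starting material
15 | methyl 3-(1H-indol-3-yl)-6-[7-(3-methylbut-2-en-1-yl)-1H-indol-3-yl]-2,4,5-trioxohexanoate (racemic) | COC(=O)C(=O)C(c1c[nH]c2ccccc12)C(=O)C(=O)Cc1c[nH]c2c(CC=C(C)C)cccc12 | intermediate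
16 | 2,5-dihydroxy-3-(1H-indol-3-yl)-6-[7-(3-methylbut-2-en-1-yl)-1H-indol-3-yl]cyclohexa-2,5-diene-1,4-dione | OC1=C(c2c[nH]c3ccccc23)C(=O)C(O)=C(c2c[nH]c3c(CC=C(C)C)cccc23)C1=O | intermediate
17 | 3-(1H-indol-3-yl)-2,5-dimethoxy-6-[7-(3-methylbut-2-en-1-yl)-1H-indol-3-yl]cyclohexa-2,5-diene-1,4-dione | COC1=C(c2c[nH]c3ccccc23)C(=O)C(OC)=C(c2c[nH]c3c(CC=C(C)C)cccc23)C1=O | target

**Step count.** Total: 5 steps. Longest linear sequence: 5 steps (1 to 17 through steps 1–5; 8, 9 and 14 enter as commercial materials).

**Steps most likely to fail**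

Step 3. The second addition, of a hindered enediolate to the amide next to the first tetrahedral centre, may stall. Proton transfer between the trianion and the mono-adduct may also scramble the partners and give symmetrical diones. The fallback sets out from 7 and comes back at 13. Activation with 1,1'-carbonyldiimidazole (THF, rt) would give the acyl imidazole 1-(1H-imidazol-1-yl)-2-[7-(3-methylbut-2-en-1-yl)-1H-indol-3-yl]ethan-1-one F1. C-Acylation of the potassium nitronate of commercial 3-(2-nitroethyl)-1H-indole (KOtBu, THF–DMSO, 0 °C to rt) would give the α-nitro ketone 4-(1H-indol-3-yl)-1-[7-(3-methylbut-2-en-1-yl)-1H-indol-3-yl]-3-nitrobutan-2-one F2. A buffered reductive Nef reaction (TiCl3, NH4OAc, aqueous THF) would turn the nitro-bearing carbon into the second carbonyl and return to 13.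

Step 4. Base-mediated self-aldol condensation and autoxidation of the enolisable α-diketone may outrun the ring-closing second acylation. The fallback sets out from 13 and comes back at 16. Silylation (TMSOTf, Et3N, CH2Cl2, 0 °C) would give the bis-silyl enol ether 3-{4-[7-(3-methylbut-2-en-1-yl)-1H-indol-3-yl]-2,3-bis[(trimethylsilyl)oxy]buta-1,3-dien-1-yl}-1H-indole F3. A double Mukaiyama-type C-acylation with oxalyl chloride (catalytic TMSOTf, CH2Cl2, −78 °C to rt) would form the same two ring bonds under non-basic conditions and give 16 after aqueous work-up, which also removes any N-silyl groups.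

Step 2. Allylic transposition during transmetalation may give the branched 1,1-dimethylallyl isomer, and slow oxidative addition at the electron-rich C7–Br bond beside N–H may let protodestannylation win. The fallback sets out from 4 and comes back at 6. Stille coupling with allyltributylstannane (Pd(PPh3)4, 1,4-dioxane, 100 °C), which has no regiochemical ambiguity, would give methyl 2-[7-(prop-2-en-1-yl)-1H-indol-3-yl]acetate F4. Cross-metathesis with excess 2-methylbut-2-ene (second-generation Grubbs catalyst, CH2Cl2, 40 °C) would give 6, which is saponified as in step 2.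

**Further compounds**
F1 | step 3 | 1-(1H-imidazol-1-yl)-2-[7-(3-methylbut-2-en-1-yl)-1H-indol-3-yl]ethan-1-one | O=C(Cc1c[nH]c2c(CC=C(C)C)cccc12)n1ccnc1
F2 | step 3 | 4-(1H-indol-3-yl)-1-[7-(3-methylbut-2-en-1-yl)-1H-indol-3-yl]-3-nitrobutan-2-one (racemic) | O=C(Cc1c[nH]c2c(CC=C(C)C)cccc12)C(Cc1c[nH]c2ccccc12)[N+](=O)[O-]
F3 | step 4 | 3-{4-[7-(3-methylbut-2-en-1-yl)-1H-indol-3-yl]-2,3-bis[(trimethylsilyl)oxy]buta-1,3-dien-1-yl}-1H-indole (double-bond isomer mixture) | C[Si](C)(C)OC(=Cc1c[nH]c2ccccc12)C(O[Si](C)(C)C)=Cc1c[nH]c2c(CC=C(C)C)cccc12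
F4 | step 2 | methyl 2-[7-(prop-2-en-1-yl)-1H-indol-3-yl]acetate | COC(=O)Cc1c[nH]c2c(CC=C)cccc12
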